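## Retrosynthetic overview
1. The endgame is HF desilylation, a one-flask TBS cleavage and oxidation of one side-chain CH2O group to CO2H, and Yamaguchi acylation of the equatorial hydroxyl of an anti-1,3-diol. The acyl partner is (Z)-4-acetoxy-2-methylbut-2-enoic acid, made from but-2-yn-1-ol.
2. Key disconnection: the ring–C(=CH2) bond between the two carbinol carbons comes from a semipinacol 1,2-alkenyl shift in a cis-2,3-epoxy tertiary alcohol. The resulting ketone is reduced at once by hydroxyl-directed hydride.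
3. The epoxy alcohol comes from directed epoxidation after 1,2-addition of a 2-lithioallyl ether to a 4,5,5-trisubstituted cyclohex-2-enone. That enone comes from dehydrogenation after an anti vinylcopper addition, which sets the quaternary centre.
4. The first stereocentre comes from a new nickel-catalysed enantioconvergent γ-alkenylation of racemic 4-bromo-3-methylcyclohex-2-enone.
5. Rings: the cyclohexane is bought as 3-methylcyclohex-2-enone and is never opened. The only ring formed is a transient oxirane, which the shift consumes.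

Assumption: the sense of induction of the nickel/pybox catalyst in step 4 cannot be predicted. The (S,S)-ligand is written, and its mirror image is used if a test run gives (R)-8.

Abbreviations: TBDPSO = tert-butyldiphenylsilyloxy; TBSO = tert-butyldimethylsilyloxy. The α-face is the face that carries the ring methyl group; the β-face is the opposite face.

## Route

Step 1
Reactants: 1 2-bromoprop-2-en-1-ol
Product: 2 tert-butyl[(2-bromoprop-2-en-1-yl)oxy]diphenylsilane
Conditions: TBDPSCl (1.05 equiv), imidazole (2 equiv), CH2Cl2, 0 → 25 °C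
Reagents that add atoms: tert-butyl(chloro)diphenylsilane, CC(C)(C)[Si](Cl)(c1ccccc1)c1ccccc1
Why: Imidazole-promoted O-silylation of a primary allylic alcohol, using the robust TBDPS group because it must outlast the TBS group that is cleaved in step 14; no stereocentre is formed.

Step 2
Reactants: 1 2-bromoprop-2-en-1-ol
Product: 3 tert-butyl[(2-bromoprop-2-en-1-yl)oxy]dimethylsilane
Conditions: TBSCl (1.05 equiv), imidazole (2 equiv), CH2Cl2, 0 → 25 °C
Reagents that add atoms: tert-butyl(chloro)dimethylsilane, CC(C)(C)[Si](C)(C)Cl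
Why: The same O-silylation with the more labile TBS group, which marks the allyl unit that will later be oxidised to the acrylic acid; no stereocentre is formed.

Step 3
Reactants: 4 3-methylcyclohex-2-en-1-one
Product: 5 rac-4-bromo-3-methylcyclohex-2-en-1-one
Conditions: NBS (1.05 equiv), AIBN (5 mol%), PhCF3, 80 °C, 1 h; filter, use at once
Reagents that add atoms: N-bromosuccinimide, O=C1CCC(=O)N1Br
Why: Wohl–Ziegler bromination, in which hydrogen abstraction prefers the secondary, carbonyl-conjugated allylic position C4 over the primary methyl group, and the racemate is all that step 4 needs.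

Step 4
Reactants: 2 tert-butyl[(2-bromoprop-2-en-1-yl)oxy]diphenylsilane, 5 rac-4-bromo-3-methylcyclohex-2-en-1-one
Product: 8 (4S)-4-[3-(TBDPSO)prop-1-en-2-yl]-3-methylcyclohex-2-en-1-one, via alkenyllithium 6 (not isolated), via alkenylzinc bromide 7 (not isolated)
Conditions: 2 (1.6 equiv), t-BuLi (3.2 equiv), Et2O, −78 °C; ZnBr2 (1.7 equiv), THF, −78 → 0 °C; then 5, NiCl2(dme) (10 mol%), (S,S)-2,6-bis(4-phenethyl-4,5-dihydrooxazol-2-yl)pyridine (13 mol%), DMA/THF, −20 °C
Reagents that add atoms: tert-butyllithium, [Li]C(C)(C)C (lithium of 6 only); zinc dibromide, Br[Zn]Br (zinc and bromine of 7 only)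
Why: Proposed new method: a nickel/pybox-catalysed enantioconvergent Negishi γ-alkenylation of a racemic cyclic γ-bromo enone, in which a monovalent alkenylnickel species abstracts bromine from either enantiomer of 5 to give one planar carbonyl-conjugated allyl radical, this radical recombines with the chiral divalent nickel centre, and the trivalent allyl(alkenyl)nickel reductively eliminates at C4 (conjugation is kept and C2 is flanked by C=O and the methyl-bearing carbon), so the ligand alone fixes the (S)-centre under non-basic conditions that do not enolise the product; the closest known reaction type is the stereoconvergent nickel-catalysed Negishi coupling of racemic secondary allylic chlorides, γ-chloro enoates and α-bromo ketones with alkyl-, aryl- or alkenylmetal reagents, which has not been shown for cyclic γ-halo enones or for 1,1-disubstituted alkenylzincs.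

Step 5
Reactants: 8 (4S)-4-[3-(TBDPSO)prop-1-en-2-yl]-3-methylcyclohex-2-en-1-one
Product: 10 (3R,4S)-4-[3-(TBDPSO)prop-1-en-2-yl]-3-ethenyl-3-methylcyclohexan-1-one, via trimethylsilyl enol ether 9 (not isolated)
Conditions: vinylMgBr (2.5 equiv), CuBr·SMe2 (20 mol%), TMSCl (3 equiv), DMPU (3 equiv), THF, −78 → −40 °C; then 1 M HCl, THF, 0 °C
Reagents that add atoms: vinylmagnesium bromide, C=C[Mg]Br; chlorotrimethylsilane, C[Si](C)(C)Cl (silyl group of 9 only)
Why: Copper-catalysed, TMSCl-accelerated conjugate addition, in which A(1,2) strain with the C3 methyl holds the C4 side chain pseudoaxial so that vinylcopper adds axially to the opposite face and sets the quaternary centre as (3R), with the vinyl group trans to the side chain.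

Step 6
Reactants: 10 (3R,4S)-4-[3-(TBDPSO)prop-1-en-2-yl]-3-ethenyl-3-methylcyclohexan-1-one
Product: 11 (4S,5R)-4-[3-(TBDPSO)prop-1-en-2-yl]-5-ethenyl-5-methylcyclohex-2-en-1-one
Conditions: IBX (2.5 equiv), DMSO, 70 °C
Reagents that add atoms: none
Why: IBX dehydrogenation of a ketone through its enol, where only one enone can form because the carbon beyond C2 is quaternary, so the double bond must go to the C6–C5 side and both stereocentres stay untouched.

Step 7
Reactants: 3 tert-butyl[(2-bromoprop-2-en-1-yl)oxy]dimethylsilane, 11 (4S,5R)-4-[3-(TBDPSO)prop-1-en-2-yl]-5-ethenyl-5-methylcyclohex-2-en-1-one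
Product: 13 (1S,4S,5R)-1-[3-(TBSO)prop-1-en-2-yl]-4-[3-(TBDPSO)prop-1-en-2-yl]-5-ethenyl-5-methylcyclohex-2-en-1-ol, via alkenyllithium 12 (not isolated)
Conditions: 3 (1.5 equiv), t-BuLi (3.0 equiv), Et2O, −78 °C; then 11, −78 °C; H2O quench
Reagents that add atoms: tert-butyllithium, [Li]C(C)(C)C (lithium of 12 only)
Why: 1,2-Addition of a hard alkenyllithium to the enone carbonyl, where in the half-chair that keeps the C4 side chain and the C5 vinyl group (pseudo)equatorial the axial C5 methyl shields the α-face, so equatorial attack from the β-face puts the new alkenyl group on the β-face and the hydroxyl on the α-face (1S).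

Step 8
Reactants: 13 (1S,4S,5R)-1-[3-(TBSO)prop-1-en-2-yl]-4-[3-(TBDPSO)prop-1-en-2-yl]-5-ethenyl-5-methylcyclohex-2-en-1-ol
Product: 14 (1R,2R,4R,5S,6R)-2-[3-(TBSO)prop-1-en-2-yl]-5-[3-(TBDPSO)prop-1-en-2-yl]-4-ethenyl-4-methyl-7-oxabicyclo[4.1.0]heptan-2-ol
Conditions: VO(acac)2 (5 mol%), t-BuOOH (1.3 equiv, decane), CH2Cl2, 0 °C
Reagents that add atoms: tert-butyl hydroperoxide, CC(C)(C)OO
Why: Hydroxyl-directed vanadium/hydroperoxide epoxidation, in which the vanadate ester of the pseudoaxial tertiary alcohol delivers oxygen to the α-face of the ring cis-alkene (1R,6R), while the exocyclic 1,1-disubstituted alkene is slowed by two flanking C–O bonds and by allylic strain in its reactive rotamer, and the remaining alkenes have no directing group.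

Step 9 (key step)
Reactants: 14 (1R,2R,4R,5S,6R)-2-[3-(TBSO)prop-1-en-2-yl]-5-[3-(TBDPSO)prop-1-en-2-yl]-4-ethenyl-4-methyl-7-oxabicyclo[4.1.0]heptan-2-ol
Product: 16 (1R,2R,3R,4S,5R)-2-[3-(TBSO)prop-1-en-2-yl]-4-[3-(TBDPSO)prop-1-en-2-yl]-5-ethenyl-5-methylcyclohexane-1,3-diol, via β-hydroxy ketone 15 (not isolated)
Conditions: BF3·OEt2 (30 mol%), CH2Cl2, −78 → −40 °C; then MeCN/AcOH (1:1), Me4NBH(OAc)3 (6 equiv), −30 °C; aq. potassium sodium tartrate
Reagents that add atoms: none
Why: Semipinacol rearrangement of a cis-2,3-epoxy alcohol followed by Evans–Saksena reduction: the β-alkenyl group, antiperiplanar to the breaking α C–O bond, shifts from the carbinol carbon to the adjacent oxirane carbon with inversion (side chain β and trans to the retained α-hydroxyl), and the epimerisable ketone 15 is trapped without isolation by acetoxyborohydride bound to that axial hydroxyl, which delivers hydride to the α-face and gives the 1,3-anti diol with the new hydroxyl β and cis to the side chain.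

Step 10
Reactants: 17 but-2-yn-1-ol
Product: 19 (2Z)-3-iodobut-2-en-1-ol, via cyclic alkenylaluminate 18 (not isolated)
Conditions: NaAlH2(OCH2CH2OMe)2 (1.5 equiv), THF, 0 → 25 °C; EtOAc; I2 (1.5 equiv), −78 → 0 °C; aq. work-up
Reagents that add atoms: sodium bis(2-methoxyethoxy)aluminium dihydride, [Na+].[H][Al-]([H])(OCCOC)OCCOC (aluminate part of 18 only); iodine, II
Why: Alkoxide-directed trans-hydroalumination of a propargylic alcohol places aluminium on C3 inside a five-membered ring, and iodinolysis with retention gives only the Z iodide.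

Step 11
Reactants: 19 (2Z)-3-iodobut-2-en-1-ol
Product: 20 (2Z)-3-iodobut-2-en-1-yl acetate
Conditions: Ac2O (1.3 equiv), pyridine, DMAP (2 mol%), CH2Cl2, 0 °C
Reagents that add atoms: acetic anhydride, CC(=O)OC(C)=O
Why: Simple O-acetylation, which also blocks the lactonisation to the butenolide that the free Z hydroxy acid would undergo after step 12.

Step 12
Reactants: 20 (2Z)-3-iodobut-2-en-1-yl acetate
Product: 21 (2Z)-4-acetoxy-2-methylbut-2-enoic acid
Conditions: PdCl2(PPh3)2 (3 mol%), CO (1 atm), H2O (10 equiv), Et3N (2 equiv), DMF, 25 °C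
Reagents that add atoms: carbon monoxide, [C-]#[O+]; water, O
Why: Palladium-catalysed hydroxycarbonylation, in which oxidative addition of the alkenyl carbon–iodine bond to zerovalent palladium, CO insertion and hydrolysis of the acylpalladium all retain the alkene geometry, and the CO-ligated catalyst does not ionise the allylic acetate at 25 °C.

Step 13
Reactants: 16 (1R,2R,3R,4S,5R)-2-[3-(TBSO)prop-1-en-2-yl]-4-[3-(TBDPSO)prop-1-en-2-yl]-5-ethenyl-5-methylcyclohexane-1,3-diol, 21 (2Z)-4-acetoxy-2-methylbut-2-enoic acid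
Product: 23 (1R,2S,3R,4S,5R)-2-[3-(TBSO)prop-1-en-2-yl]-4-[3-(TBDPSO)prop-1-en-2-yl]-5-ethenyl-3-hydroxy-5-methylcyclohexyl (2Z)-4-acetoxy-2-methylbut-2-enoate, via mixed anhydride 22 (not isolated)
Conditions: 21 (1.5 equiv), 2,4,6-trichlorobenzoyl chloride (1.5 equiv), Et3N (3 equiv), toluene, 25 °C; then 16, 75 °C, no DMAP
Reagents that add atoms: 2,4,6-trichlorobenzoyl chloride, O=C(Cl)c1c(Cl)cc(Cl)cc1Cl (aroyl group of 22 only)
Why: Yamaguchi esterification run without a nucleophilic catalyst so that the Z enoate cannot isomerise by addition–elimination, and selective for the equatorial C1 hydroxyl next to a CH2 group because the C3 hydroxyl is axial, sits between two branched carbons and is syn-axial to the methyl group.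

Step 14
Reactants: 23 (1R,2S,3R,4S,5R)-2-[3-(TBSO)prop-1-en-2-yl]-4-[3-(TBDPSO)prop-1-en-2-yl]-5-ethenyl-3-hydroxy-5-methylcyclohexyl (2Z)-4-acetoxy-2-methylbut-2-enoate
Product: 26 2-[(1S,2R,3S,4R,6R)-6-{[(2Z)-4-acetoxy-2-methylbut-2-enoyl]oxy}-3-[3-(TBDPSO)prop-1-en-2-yl]-4-ethenyl-2-hydroxy-4-methylcyclohexyl]prop-2-enoic acid, via allylic alcohol 24 (not isolated), via enal 25 (not isolated)
Conditions: Bi(OTf)3 (10 mol%), TEMPO (20 mol%), PhI(OAc)2 (1.3 equiv), MeCN/H2O (20:1), 25 °C; then t-BuOH, 2-methylbut-2-ene, NaH2PO4, NaClO2, 0 → 25 °C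
Reagents that add atoms: sodium chlorite, [Na+].[O-]Cl=O
Why: One-flask oxidative desilylation followed by Pinnick oxidation, in which acid-catalysed hydrolysis frees only the primary TBS ether (TBDPS stays), the oxoammonium salt oxidises the primary allylic alcohol but not the hindered axial secondary one, and chlorite takes the enal to the acid without touching alkenes, esters or stereocentres.

Step 15
Reactants: 26 2-[(1S,2R,3S,4R,6R)-6-{[(2Z)-4-acetoxy-2-methylbut-2-enoyl]oxy}-3-[3-(TBDPSO)prop-1-en-2-yl]-4-ethenyl-2-hydroxy-4-methylcyclohexyl]prop-2-enoic acid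
Product: 27 2-[(1S,2R,3S,4R,6R)-6-{[(2Z)-4-acetoxy-2-methylbut-2-enoyl]oxy}-4-ethenyl-2-hydroxy-3-(3-hydroxyprop-1-en-2-yl)-4-methylcyclohexyl]prop-2-enoic acid (CNP0261293.1)
Conditions: HF·pyridine, pyridine/THF, 0 → 25 °C
Reagents that add atoms: none
Why: Fluoride-driven Si–O cleavage under mildly acidic conditions that spare the acetate and the enoate, and the free hydroxy acid does not lactonise because a trans-fused lactone would need the chair in which the vinyl, acyloxy and hydroxypropenyl groups are all axial.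

## Compound list
1 | 2-bromoprop-2-en-1-ol | C=C(Br)CO | starting material
2 | tert-butyl[(2-bromoprop-2-en-1-yl)oxy]diphenylsilane | C=C(Br)CO[Si](c1ccccc1)(c2ccccc2)C(C)(C)C | intermediate
3 | tert-butyl[(2-bromoprop-2-en-1-yl)oxy]dimethylsilane | C=C(Br)CO[Si](C)(C)C(C)(C)C | intermediate
4 | 3-methylcyclohex-2-en-1-one | CC1=CC(=O)CCC1 | starting material
5 | rac-4-bromo-3-methylcyclohex-2-en-1-one | CC1=CC(=O)CCC1Br | intermediate
6 | [3-(TBDPSO)prop-1-en-2-yl]lithium | [Li]C(=C)CO[Si](c1ccccc1)(c2ccccc2)C(C)(C)C | intermediate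
7 | bromo[3-(TBDPSO)prop-1-en-2-yl]zinc | Br[Zn]C(=C)CO[Si](c1ccccc1)(c2ccccc2)C(C)(C)C | intermediate
8 | (4S)-4-[3-(TBDPSO)prop-1-en-2-yl]-3-methylcyclohex-2-en-1-one | CC1=CC(=O)CC[C@@H]1C(=C)CO[Si](c2ccccc2)(c3ccccc3)C(C)(C)C | intermediate
9 | {[(3R,4S)-4-[3-(TBDPSO)prop-1-en-2-yl]-3-ethenyl-3-methylcyclohex-1-en-1-yl]oxy}trimethylsilane | C=C[C@@]1(C)C=C(O[Si](C)(C)C)CC[C@@H]1C(=C)CO[Si](c2ccccc2)(c3ccccc3)C(C)(C)C | intermediate
10 | (3R,4S)-4-[3-(TBDPSO)prop-1-en-2-yl]-3-ethenyl-3-methylcyclohexan-1-one | C=C[C@@]1(C)CC(=O)CC[C@@H]1C(=C)CO[Si](c2ccccc2)(c3ccccc3)C(C)(C)C | intermediate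
11 | (4S,5R)-4-[3-(TBDPSO)prop-1-en-2-yl]-5-ethenyl-5-methylcyclohex-2-en-1-one | C=C[C@@]1(C)CC(=O)C=C[C@@H]1C(=C)CO[Si](c2ccccc2)(c3ccccc3)C(C)(C)C | intermediate
12 | [3-(TBSO)prop-1-en-2-yl]lithium | [Li]C(=C)CO[Si](C)(C)C(C)(C)C | intermediate
13 | (1S,4S,5R)-1-[3-(TBSO)prop-1-en-2-yl]-4-[3-(TBDPSO)prop-1-en-2-yl]-5-ethenyl-5-methylcyclohex-2-en-1-ol | C=C[C@@]1(C)C[C@@](O)(C(=C)CO[Si](C)(C)C(C)(C)C)C=C[C@@H]1C(=C)CO[Si](c2ccccc2)(c3ccccc3)C(C)(C)C | intermediate
14 | (1R,2R,4R,5S,6R)-2-[3-(TBSO)prop-1-en-2-yl]-5-[3-(TBDPSO)prop-1-en-2-yl]-4-ethenyl-4-methyl-7-oxabicyclo[4.1.0]heptan-2-ol | C=C[C@@]1(C)C[C@@](O)(C(=C)CO[Si](C)(C)C(C)(C)C)[C@@H]2O[C@@H]2[C@@H]1C(=C)CO[Si](c3ccccc3)(c4ccccc4)C(C)(C)C | intermediate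
15 | (2S,3R,4S,5R)-2-[3-(TBSO)prop-1-en-2-yl]-4-[3-(TBDPSO)prop-1-en-2-yl]-5-ethenyl-3-hydroxy-5-methylcyclohexan-1-one | C=C[C@@]1(C)CC(=O)[C@@H](C(=C)CO[Si](C)(C)C(C)(C)C)[C@H](O)[C@@H]1C(=C)CO[Si](c2ccccc2)(c3ccccc3)C(C)(C)C | intermediate
16 | (1R,2R,3R,4S,5R)-2-[3-(TBSO)prop-1-en-2-yl]-4-[3-(TBDPSO)prop-1-en-2-yl]-5-ethenyl-5-methylcyclohexane-1,3-diol | C=C[C@@]1(C)C[C@@H](O)[C@@H](C(=C)CO[Si](C)(C)C(C)(C)C)[C@H](O)[C@@H]1C(=C)CO[Si](c2ccccc2)(c3ccccc3)C(C)(C)C | intermediate
17 | but-2-yn-1-ol | CC#CCO | starting material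
18 | sodium 2,2-bis(2-methoxyethoxy)-3-methyl-2,5-dihydro-1,2-oxaaluminol-2-uide | CC1=CCO[Al-]1(OCCOC)OCCOC.[Na+] | intermediate
19 | (2Z)-3-iodobut-2-en-1-ol | C/C(I)=C/CO | intermediate
20 | (2Z)-3-iodobut-2-en-1-yl acetate | C/C(I)=C/COC(C)=O | intermediate
21 | (2Z)-4-acetoxy-2-methylbut-2-enoic acid | O=C(O)/C(C)=C\COC(C)=O | intermediate
22 | (2Z)-4-acetoxy-2-methylbut-2-enoic 2,4,6-trichlorobenzoic anhydride | O=C(OC(=O)/C(C)=C\COC(C)=O)c1c(Cl)cc(Cl)cc1Cl | intermediate
23 | (1R,2S,3R,4S,5R)-2-[3-(TBSO)prop-1-en-2-yl]-4-[3-(TBDPSO)prop-1-en-2-yl]-5-ethenyl-3-hydroxy-5-methylcyclohexyl (2Z)-4-acetoxy-2-methylbut-2-enoate | C=C[C@@]1(C)C[C@@H](OC(=O)/C(C)=C\COC(C)=O)[C@@H](C(=C)CO[Si](C)(C)C(C)(C)C)[C@H](O)[C@@H]1C(=C)CO[Si](c2ccccc2)(c3ccccc3)C(C)(C)C | intermediate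
24 | (1R,2S,3R,4S,5R)-4-[3-(TBDPSO)prop-1-en-2-yl]-5-ethenyl-3-hydroxy-2-(3-hydroxyprop-1-en-2-yl)-5-methylcyclohexyl (2Z)-4-acetoxy-2-methylbut-2-enoate | C=C[C@@]1(C)C[C@@H](OC(=O)/C(C)=C\COC(C)=O)[C@@H](C(=C)CO)[C@H](O)[C@@H]1C(=C)CO[Si](c2ccccc2)(c3ccccc3)C(C)(C)C | intermediate
25 | (1R,2S,3R,4S,5R)-4-[3-(TBDPSO)prop-1-en-2-yl]-5-ethenyl-3-hydroxy-5-methyl-2-(3-oxoprop-1-en-2-yl)cyclohexyl (2Z)-4-acetoxy-2-methylbut-2-enoate | C=C[C@@]1(C)C[C@@H](OC(=O)/C(C)=C\COC(C)=O)[C@@H](C(=C)C=O)[C@H](O)[C@@H]1C(=C)CO[Si](c2ccccc2)(c3ccccc3)C(C)(C)C | intermediate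
26 | 2-[(1S,2R,3S,4R,6R)-6-{[(2Z)-4-acetoxy-2-methylbut-2-enoyl]oxy}-3-[3-(TBDPSO)prop-1-en-2-yl]-4-ethenyl-2-hydroxy-4-methylcyclohexyl]prop-2-enoic acid | C=C[C@@]1(C)C[C@@H](OC(=O)/C(C)=C\COC(C)=O)[C@@H](C(=C)C(=O)O)[C@H](O)[C@@H]1C(=C)CO[Si](c2ccccc2)(c3ccccc3)C(C)(C)C | intermediate
27 | 2-[(1S,2R,3S,4R,6R)-6-{[(2Z)-4-acetoxy-2-methylbut-2-enoyl]oxy}-4-ethenyl-2-hydroxy-3-(3-hydroxyprop-1-en-2-yl)-4-methylcyclohexyl]prop-2-enoic acid | C=C[C@@]1(C)C[C@@H](OC(=O)/C(C)=C\COC(C)=O)[C@@H](C(=C)C(=O)O)[C@H](O)[C@@H]1C(=C)CO | target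

## Step count and risks
Total steps: 15.

Longest linear sequence: 10 steps. From 4 these are steps 3–9 and 13–15. The sequence from 1 through steps 1, 4–9 and 13–15 has the same length.

**Step 4 (the new reaction).**
- Risks are loss of HBr from 5 (which leads to m-cresol), coupling at C2, and low enantioselectivity.
- The fallback uses known chemistry and sets out from 5 and 7. An achiral Negishi alkenyl–allyl coupling with Pd(PPh3)4 in THF at 0 °C gives the racemic enone F1.
- Corey–Bakshi–Shibata reduction with (R)-Me-CBS and catecholborane delivers hydride to the same carbonyl face of both enantiomers. It therefore gives two diastereomers that separate on silica: the (1S,4S)-allylic alcohol F2 and the (1S,4R)-allylic alcohol F3.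
- Oxidation of F2 with MnO2 comes back to the route at 8. At most half of the material is recovered.

**Step 7.**
- The half-chair with the vinyl group and the C4 side chain diaxial may compete, which would erode facial selectivity. The bis-allylic alcohol 13 also leaves step 8 a chemoselectivity question.
- The fallback sets out from 11. Reagent-controlled Corey–Bakshi–Shibata reduction with (R)-Me-CBS and BH3·SMe2 gives the (1S,4S,5R)-allylic alcohol F4.
- VO(acac)2/t-BuOOH now has only one allylic alkene to epoxidise and gives the α-epoxy alcohol F5.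
- Dess–Martin periodinane gives the α-epoxy ketone F6.
- Alkenyllithium 12 then adds anti to the neighbouring oxirane oxygen, from the β-face. The sequence comes back to the route at 14.

**Step 9.**
- Risks are attack of the silyl ether oxygen on the activated oxirane, and dehydration or epimerisation of 15 before it is reduced.
- The fallback gives up the rearrangement. It sets out from 11 and passes through F4 and F5 as above.
- Alkenyllithium 12 (3 equiv) with BF3·OEt2 at −78 °C opens the oxirane of F5. Attack occurs with inversion at the carbon next to the carbinol, which is remote from the branched C5, and gives the (1S,2R,3R,4S,5R)-diol F7.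
- A Mitsunobu reaction (PPh3, DIAD, acid 21) at the less hindered C1 hydroxyl installs the ester with inversion. The sequence comes back to the route at 23.

## Further compounds
F1 | step 4 | rac-4-[3-(TBDPSO)prop-1-en-2-yl]-3-methylcyclohex-2-en-1-one | CC1=CC(=O)CCC1C(=C)CO[Si](c2ccccc2)(c3ccccc3)C(C)(C)C
F2 | step 4 | (1S,4S)-4-[3-(TBDPSO)prop-1-en-2-yl]-3-methylcyclohex-2-en-1-ol | CC1=C[C@@H](O)CC[C@@H]1C(=C)CO[Si](c2ccccc2)(c3ccccc3)C(C)(C)C
F3 | step 4 | (1S,4R)-4-[3-(TBDPSO)prop-1-en-2-yl]-3-methylcyclohex-2-en-1-ol | CC1=C[C@@H](O)CC[C@H]1C(=C)CO[Si](c2ccccc2)(c3ccccc3)C(C)(C)C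
F4 | step 7 | (1S,4S,5R)-4-[3-(TBDPSO)prop-1-en-2-yl]-5-ethenyl-5-methylcyclohex-2-en-1-ol | C=C[C@@]1(C)C[C@H](O)C=C[C@@H]1C(=C)CO[Si](c2ccccc2)(c3ccccc3)C(C)(C)C
F5 | step 7 | (1S,2S,4R,5S,6R)-5-[3-(TBDPSO)prop-1-en-2-yl]-4-ethenyl-4-methyl-7-oxabicyclo[4.1.0]heptan-2-ol | C=C[C@@]1(C)C[C@H](O)[C@@H]2O[C@@H]2[C@@H]1C(=C)CO[Si](c3ccccc3)(c4ccccc4)C(C)(C)C
F6 | step 7 | (1R,4R,5S,6R)-5-[3-(TBDPSO)prop-1-en-2-yl]-4-ethenyl-4-methyl-7-oxabicyclo[4.1.0]heptan-2-one | C=C[C@@]1(C)CC(=O)[C@@H]2O[C@@H]2[C@@H]1C(=C)CO[Si](c3ccccc3)(c4ccccc4)C(C)(C)C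
F7 | step 9 | (1S,2R,3R,4S,5R)-2-[3-(TBSO)prop-1-en-2-yl]-4-[3-(TBDPSO)prop-1-en-2-yl]-5-ethenyl-5-methylcyclohexane-1,3-diol | C=C[C@@]1(C)C[C@H](O)[C@@H](C(=C)CO[Si](C)(C)C(C)(C)C)[C@H](O)[C@@H]1C(=C)CO[Si](c2ccccc2)(c3ccccc3)C(C)(C)C
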